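# Proposed synthesis of CNP0064734.1 through a truxinate photodimer and oxidative ring-opening arylation

Numbering used throughout: 1 4-methoxybenzaldehyde; 2 2-acetyl-1-methylimidazole; 3 the cinnamoyl imidazole; 4 its all-trans head-to-head dimer; 5 3,5-dimethoxyphenol; 6 the mono-imidazolium salt of 4; 7 the mono aryl ester; 8 1,2,3,4-tetramethoxybenzene; 9 its aryllithium; 10 the derived boronate; 11 2,3,4,5-tetramethoxyphenol; 12 the imidazolium salt of 7; 13 the mixed bis(aryl ester); 14 the 3,4-trans bis-lactone octamethyl ether; 15 its bis-enolate; 16 the 3,4-cis bis-lactone octamethyl ether; 17 the target.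

## Analysis of the target

The target 17 consists of two 4-aryl-3,4-dihydrocoumarin (chroman-2-one) units joined by one bond between their C3 atoms (C3–C3′). Ring A, in the unprimed half, is a 5,7-dihydroxylated, phloroglucinol-type benzo ring. Ring B, in the primed half, carries hydroxyl groups at C5′, C6′, C7′ and C8′ and is therefore fully substituted. Each C4 bears a 4-hydroxyphenyl group.

The four stereocentres C4, C3, C3′ and C4′ are contiguous and have the configuration 3S,4R,3′S,4′R. In each lactone ring the 4-aryl group and the C3–C3′ bond are cis. The two halves have like configuration, so apart from the oxygenation of rings A and B the molecule is C2-symmetric.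

The 3,4-cis arrangement is expected to be the less stable one in each lactone, and C3–H and C3′–H are acidic (alpha to an aryl ester), so these centres can drift to trans through enolisation. The lactones also open with base and nucleophiles, C4 and C4′ are doubly benzylic, and the free tetrahydroxylated ring B is very easily oxidised by air.

The difficulty is threefold: four adjacent stereocentres, two of which are epimerisable and must end in the less stable arrangement; two halves that differ only in two oxygen atoms; and a hexasubstituted ring B.

The strategy rests on the chain aryl–C4–C3–C3′–C4′–aryl, flanked by the carbonyl carbons C2 and C2′. It is two identical 4-oxygenated cinnamoyl units joined head to head at their alpha carbons. That is a δ-truxinate (an all-trans 3,4-diarylcyclobutane-1,2-dicarboxylate) in which the strained ring bond between the two benzylic carbons (C4–C4′) has been exchanged for the bonds C4–C4a to ring A and C4′–C4a′ to ring B.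

## Retrosynthetic reasoning

**17 from 16 (eight O–CH3 bonds).** All eight phenols are carried as methyl ethers and released last. Free phenols would not survive the oxidative ring opening or the strong base used before it. The methyl ethers are already present in 1, 5 and 8, so no protection steps are spent. The forward step must cleave eight aryl methyl ethers without opening the lactones or disturbing C3 and C3′.

**16 from 14 (C3–H and C3′–H).** No skeletal bond is cut; the two epimerisable centres are inverted. This is needed because the ring-forming step that makes C4–C4a and C4′–C4a′ is expected to place each new aryl bond trans to the C3 substituent, so the cis lactones cannot come out of it directly. In 14 the information therefore sits at C4 and C4′, which must already be 4R,4′R. Deprotonation to the planar bis-enolate 15 and protonation of each C3 on the face away from its 4-aryl group should then give the cis lactones of 16. This fixes 14 as the 3R,4R,3′R,4′R isomer.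

**14 from 13 (cut C4–C4a and C4′–C4a′, join C4–C4′).** Each cut bond runs from a benzylic carbon to the position ortho to a phenol ester oxygen, which is a Friedel–Crafts retron. Once both are removed, C4 and C4′ are 1,4-related across C3–C3′, and joining them gives the cyclobutane of 13. Two lactone rings and two stereocentres are thereby traced back to one C2-symmetric core carrying two phenol esters. The forward reaction has to take two electrons out of the strained benzylic–benzylic bond, let each benzylic carbon be captured by the arene of its own ester, and do so trans to the C3 substituent.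

**13 from 7 and 11, and 7 from 4 and 5 (two ester C–O bonds).** The acyl groups of 4 are 2-acylimidazoles. After N-methylation (6, 12) they become acyl donors toward phenols. The two acyl groups of 4 are homotopic, so the first esterification needs only mono-functionalisation and no choice between sites; the second has only one imidazole left. Phenol 11 is not an article of commerce in quantity and is traced to 8 by replacing one aryl C–H by C–OH through 9 and 10.

**4 from two molecules of 3 (cut C1–C2 and C3–C4 of the cyclobutane).** At this stage both halves are identical, so the ring is a head-to-head dimer of one enone. The imidazole serves twice: as the binding site for a chiral acid in the photoreaction and as the latent leaving group for the esters. The forward reaction must be head to head, all-trans and enantioselective for the (1R,2R,3S,4S) isomer. Of the four centres it sets, C1 and C2 are the ones that steer everything after it.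

**3 from 1 and 2 (the C=C bond).** An aldol condensation between a non-enolisable aldehyde and a methyl ketone; nothing else needs to be controlled.

## Alternatives that were turned down

**Alternative 1:** Biomimetic arylation of a dilactone.
- **Disconnection:** C4–C4a, C4′–C4a′ and both lactone C–O bonds. This leads back to the cis-fused dilactone A2 (2,6-bis(4-hydroxyphenyl)-3,7-dioxabicyclo[3.3.0]octane-4,8-dione, aryl groups exo), phloroglucinol A3 and the phenol 11.
- **Forward key step:** under a Lewis acid each benzylic C–O bond of A2 is opened by an arene, first A3 and then 11. Each carboxylic acid so released closes on the neighbouring phenol, which would give the tetramethyl ether A1 in one pot.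
- **For it:** it is the shortest conceivable route. A2 arises in one oxidative coupling of a cinnamic acid and A1 is one demethylation away from 17. Ring A and the hydroxyphenyl groups need no protection, and the C3–C3′ bond with its like configuration is present from the start. On step count and atom economy it is clearly stronger than the chosen route.
- **Against it:**
  - A2 comes from a radical coupling and is racemic, with no handle for a catalyst.
  - Its two benzylic carbons are related by a C2 axis. Two different free arenes offered in turn would give both symmetrical bis-adducts beside A1, and the more nucleophilic A3 would tend to take both positions.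
  - The arenes attack from outside, so no tether fixes the face of the benzylic cation.
  - The C3/C4 relation is not solved either: rear-side displacement of the lactone oxygen places the new aryl group trans to the C3 substituent, exactly as in the chosen route.
- **Comparison:** the chosen strategy spends more steps. In return it has a catalytic source of absolute configuration and esters that bind each arene to its own benzylic carbon before the C–C bonds are made. The two halves are told apart by an ordinary mono-functionalisation and not in the bond-forming event.

**Alternative 2:** Ring B by cyclobutenone ring expansion.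
- **Disconnection:** ring B itself, through C4a′–C5′ and the bonds of a four-membered ring, back to a squaric ester and a metallated 4-aryl-2-ethoxy-dihydropyran.
- **Forward key step:** heating the 4-hydroxycyclobutenone adduct opens it to a dienylketene (4π electrocyclic opening). The ketene closes onto C5 of the dihydropyran (6π closure) and tautomerises to the hydroquinone A4, (2,4-cis)-2-ethoxy-6,7-dimethoxy-4-(4-methoxyphenyl)chromane-5,8-diol.
- **For it:** every oxygen of the hexasubstituted ring B is placed by construction. There is no question of regiochemistry or of how a crowded arene behaves toward an electrophile, and C4′ is in place before the ring exists. On that one point it is more secure than a Friedel–Crafts closure.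
- **Against it:**
  - It builds in several steps a ring that the chosen route buys as 8.
  - A4 is only the ring B half, at the lactol oxidation level, with C3′ still a methylene group.
  - The central C3–C3′ bond between two hindered secondary carbons, three of the four stereocentres and the whole ring A half remain to be made. The likely way is a coupling of two different lactone enolates, which has no inherent preference for the mixed product.
- **Comparison:** the chosen strategy makes C3–C3′ first, in the step that also introduces chirality, and obtains ring B in one step from 8. What it gives up is the certainty about the ring B closure.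

**Alternative 3:** Ring A by Claisen annulation of a malonate.
- **Disconnection:** ring A through C5–C6 and C8–C8a, back to a 2-substituted malonyl dichloride and the dienolate of a 3-oxoglutarate diester.
- **Forward key step:** double C-acylation (Claisen, then Dieckmann) and aromatisation, after which the new ortho hydroxyl closes the lactone. The product is A5, dimethyl (4R)-5,7-dihydroxy-4-(4-methoxyphenyl)-2-oxochromane-6,8-dicarboxylate.
- **For it:** the C4–C4a bond exists before ring A does, so no Friedel–Crafts step is needed on that side. C4 could be set early by an asymmetric conjugate addition while the malonate is made. In this respect it is as strong as, or stronger than, the chosen route.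
- **Against it:**
  - Ring A is the cheapest part of the molecule; its oxygenation pattern is available as 5.
  - The two ester groups at C6 and C8 are ballast and must be removed by a double dealkoxycarbonylation.
  - As in alternative 2, only one half results, with C3 unsubstituted, so the C3–C3′ bond and its stereocentres are again left to a late coupling.
- **Comparison:** the chosen strategy takes both aromatic rings from the shelf and joins the two halves at the outset. It offers convergence and brevity where alternative 3 offers early control of C4.

Key step: step 2

## Assumptions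

- The enantiomer of the phosphoric acid that leads to the (1R,2R,3S,4S) dimer 4 is fixed in a first screen, and step 2 is written for it.
- The two ring closures of step 6 are taken to be 3,4-trans (reasons in that step). This is why the route is entered with the (1R,2R,3S,4S) dimer and why step 7 is needed.

## Route

Step 1
Reactants: 1 4-methoxybenzaldehyde; 2 2-acetyl-1-methylimidazole
Product: 3 (E)-3-(4-methoxyphenyl)-1-(1-methyl-1H-imidazol-2-yl)prop-2-en-1-one
Conditions: KOH (20 mol%), EtOH/H2O, rt
Reagents that add atoms: none
Why: Claisen–Schmidt aldol condensation; the aldehyde cannot enolise, the methyl ketone is the only enolate source, and E1cB loss of water should give the conjugated E alkene.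

Step 2
Reactants: 3 (E)-3-(4-methoxyphenyl)-1-(1-methyl-1H-imidazol-2-yl)prop-2-en-1-one (two molecules)
Product: 4 [(1R,2R,3S,4S)-3,4-bis(4-methoxyphenyl)cyclobutane-1,2-diyl]bis[(1-methyl-1H-imidazol-2-yl)methanone] (all-trans; δ-truxinate type)
Conditions: TRIP (20 mol%; the antipode that gives (1R,2R,3S,4S)-4), Ru(bpy)3(PF6)2 (2 mol%), blue LEDs (450 nm), CH2Cl2 (degassed), −40 °C
Reagents that add atoms: none
Why: The acid (TRIP = 3,3′-bis(2,4,6-triisopropylphenyl)-1,1′-binaphthyl-2,2′-diyl hydrogen phosphate) binds 3 at the imidazole nitrogen and the carbonyl oxygen, which lowers the triplet energy of the bound enone; Ru(bpy)3(PF6)2 is taken as sensitiser because its triplet energy should reach only this bound enone, whereas a higher-energy sensitiser such as fac-Ir(ppy)3 would also excite free 3 and open a racemic channel. Energy transfer gives the enone triplet, which joins its alpha carbon to the alpha carbon of a ground-state molecule of 3; this forms C1–C2 of the future ring (C3–C3′ of the target) and leaves a triplet 1,4-diradical with both spins on 4-methoxybenzylic carbons. After spin inversion the two benzylic radicals combine to form C3–C4 of the ring (the temporary C4–C4′ bond in target numbering) and so close the four-membered ring, a stepwise closure by radical recombination and not a concerted cycloaddition. The closest known reaction type is the acid-catalysed, triplet-sensitised enantioselective head-to-head [2+2] dimerisation of cinnamoyl 2-acylimidazoles to δ-truxinate-type cyclobutanes. C1 and C2 are set in the first bond formation inside the chiral ion pair, in which the 3,3′-aryl groups of the acid screen one face of the bound enone (catalyst control). C3 and C4 are set in the ring closure under substrate control: the diradical should live long enough to rotate and close with each aryl group trans to its acyl neighbour and to the other aryl group, the least strained arrangement. The step needs head-to-head regioselectivity, which the doubly benzylic diradical secures, all-trans diastereoselectivity, which strain in the closing ring secures, and enantioselectivity, which rests on the acid and on keeping the unbound channel closed.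

Step 3
Reactants: 4 [(1R,2R,3S,4S)-3,4-bis(4-methoxyphenyl)cyclobutane-1,2-diyl]bis[(1-methyl-1H-imidazol-2-yl)methanone]; 5 3,5-dimethoxyphenol
Product: 7 3,5-dimethoxyphenyl (1R,2R,3S,4S)-3,4-bis(4-methoxyphenyl)-2-(1-methyl-1H-imidazole-2-carbonyl)cyclobutane-1-carboxylate, via mono(1,3-dimethylimidazolium) triflate 6 (not isolated)
Conditions: MeOTf (0.9 equiv), CH2Cl2, −20 °C → rt; then 5, DABCO (20 mol%), 0 °C → rt
Reagents that add atoms: none
Why: N-methylation turns one 2-acylimidazole into a 2-acylimidazolium, which the phenol attacks in an addition–elimination with loss of the 1,3-dimethylimidazolium ylide (known activation of 2-acylimidazoles for acyl transfer); the two imidazoles are homotopic, so only the degree of methylation matters, and the cationic 6 should be methylated a second time more slowly than 4. Unreacted 4 (dibasic), 7 (monobasic) and any neutral bis-ester differ in basicity and should separate easily, and 4 is recycled; the weak base keeps ketene formation out, and the all-trans ring is the stable arrangement, so C1 and C2 should hold.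

Step 4
Reactants: 8 1,2,3,4-tetramethoxybenzene
Product: 11 2,3,4,5-tetramethoxyphenol, via 2,3,4,5-tetramethoxyphenyllithium 9 (not isolated), via dimethyl 2,3,4,5-tetramethoxyphenylboronate 10 (not isolated)
Conditions: n-BuLi, TMEDA, THF, 0 °C; B(OMe)3, −78 °C → rt; then H2O2 (30% aq), AcOH, 0 °C → rt
Reagents that add atoms: hydrogen peroxide, OO
Why: Directed ortho-lithiation next to a methoxy group (both free positions of 8 are equivalent), borylation, and oxidation of the aryl boronate with 1,2-shift of the aryl group from boron to oxygen; the acidic oxidation spares the electron-rich phenol.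

Step 5
Reactants: 7 3,5-dimethoxyphenyl (1R,2R,3S,4S)-3,4-bis(4-methoxyphenyl)-2-(1-methyl-1H-imidazole-2-carbonyl)cyclobutane-1-carboxylate; 11 2,3,4,5-tetramethoxyphenol
Product: 13 1-(3,5-dimethoxyphenyl) 2-(2,3,4,5-tetramethoxyphenyl) (1R,2R,3S,4S)-3,4-bis(4-methoxyphenyl)cyclobutane-1,2-dicarboxylate, via 1,3-dimethylimidazolium triflate 12 (not isolated)
Conditions: MeOTf (1.1 equiv), CH2Cl2, 0 °C → rt; then 11, DABCO (20 mol%), rt
Reagents that add atoms: none
Why: The same N-methylation and acyl transfer as in step 3; only one imidazole is left and the aryl ester and the methoxyarenes are inert to MeOTf, so no selectivity is asked for.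

Step 6
Reactants: 13 1-(3,5-dimethoxyphenyl) 2-(2,3,4,5-tetramethoxyphenyl) (1R,2R,3S,4S)-3,4-bis(4-methoxyphenyl)cyclobutane-1,2-dicarboxylate
Product: 14 (3R,4R)-5,7-dimethoxy-4-(4-methoxyphenyl)-3-[(3R,4R)-5,6,7,8-tetramethoxy-4-(4-methoxyphenyl)-2-oxochroman-3-yl]chroman-2-one (3,4-trans in both lactone rings)
Conditions: anodic oxidation (graphite anode, Pt cathode, undivided cell, constant current, 2.2 F/mol), (2,4-Br2C6H3)3N (20 mol%), n-Bu4NPF6, CH2Cl2/HFIP (4:1), 0 °C, high dilution
Reagents that add atoms: none
Why: Proposed new method: the anodically formed aminium ion removes one electron from the 1,2-bis(4-methoxyphenyl)cyclobutane unit, whose strained benzylic–benzylic bond lengthens and is attacked from the rear at one benzylic carbon by the ortho position of the neighbouring aryl ester (three-electron SN2 with inversion, then loss of a proton), closing the first lactone; the benzylic radical left at the other carbon is oxidised to the cation and captured in the same way by the second aryl ester, while protons are reduced to hydrogen at the cathode. The closest known reaction types are the radical-cation cleavage and cycloreversion of 1,2-diarylcyclobutanes and the nucleophile-assisted opening of arylcyclopropane radical cations with inversion; the intramolecular six-ring capture by the doubly activated arenes must outrun loss of the C1–C2 bond (cycloreversion to two cinnamates) and closure onto the other anisyl ring (tetralin). Rear-side attack on the all-trans ring, and for the second closure a half-chair with the anisyl group pseudo-axial (away from the peri methoxy group) and anti to the large C3 substituent, should place each new aryl–C4 bond trans to the C3 substituent, so that (1R,2R) of 13 is relayed to 4R,4′R.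

Step 7
Reactants: 14 (3R,4R)-5,7-dimethoxy-4-(4-methoxyphenyl)-3-[(3R,4R)-5,6,7,8-tetramethoxy-4-(4-methoxyphenyl)-2-oxochroman-3-yl]chroman-2-one
Product: 16 (3S,4R)-5,7-dimethoxy-4-(4-methoxyphenyl)-3-[(3S,4R)-5,6,7,8-tetramethoxy-4-(4-methoxyphenyl)-2-oxochroman-3-yl]chroman-2-one (3,4-cis in both lactone rings), via dilithium bis-enolate 15 (not isolated)
Conditions: LDA (2.5 equiv), THF, −78 °C; then 2,6-di-tert-butyl-4-methylphenol (5 equiv), −78 °C; then aq NH4Cl
Reagents that add atoms: none
Why: Double deprotonation alpha to the two aryl esters gives the bis-enolate 15, in which A(1,3) strain and the peri methoxy group hold each 4-anisyl group pseudo-axial over one face of its enolate. The hindered phenol should protonate each C3 from the open face, anti to that aryl group (kinetic protonation of an enolate), which gives the less stable 3,4-cis lactone. C4 and C4′ are untouched and now control C3 and C3′.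

Step 8
Reactants: 16 (3S,4R)-5,7-dimethoxy-4-(4-methoxyphenyl)-3-[(3S,4R)-5,6,7,8-tetramethoxy-4-(4-methoxyphenyl)-2-oxochroman-3-yl]chroman-2-one
Product: 17 (3S,4R)-5,7-dihydroxy-4-(4-hydroxyphenyl)-3-[(3S,4R)-5,6,7,8-tetrahydroxy-4-(4-hydroxyphenyl)-2-oxochroman-3-yl]chroman-2-one (the target)
Conditions: BBr3 (16 equiv), CH2Cl2, −78 → 0 °C; then degassed H2O, 0 °C, work-up under argon
Reagents that add atoms: none
Why: Lewis acid cleavage of aryl methyl ethers (boron–oxygen adduct, then SN2 attack of bromide at methyl); aryl lactones are normally stable to BBr3 at low temperature and no base is present that could enolise C3 or C3′. If a lactone opens and recloses on the other ortho oxygen, the same compound results, because each of rings A and B is symmetrical about its C4a–C7 axis.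

## Compound list

1 | 4-methoxybenzaldehyde | COc1ccc(C=O)cc1 | starting material
2 | 2-acetyl-1-methylimidazole | CC(=O)c1nccn1C | starting material
3 | (E)-3-(4-methoxyphenyl)-1-(1-methyl-1H-imidazol-2-yl)prop-2-en-1-one | COc1ccc(/C=C/C(=O)c2nccn2C)cc1 | intermediate
4 | [(1R,2R,3S,4S)-3,4-bis(4-methoxyphenyl)cyclobutane-1,2-diyl]bis[(1-methyl-1H-imidazol-2-yl)methanone] | O=C(c1nccn1C)[C@@H]1[C@@H](c2ccc(OC)cc2)[C@H](c2ccc(OC)cc2)[C@H]1C(=O)c1nccn1C | intermediate
5 | 3,5-dimethoxyphenol | COc1cc(O)cc(OC)c1 | starting material
6 | 1,3-dimethyl-2-{[(1R,2R,3S,4S)-3,4-bis(4-methoxyphenyl)-2-(1-methyl-1H-imidazole-2-carbonyl)cyclobutyl]carbonyl}imidazolium triflate (formed in the flask in step 3) | O=C(c1n(C)cc[n+]1C)[C@@H]1[C@@H](c2ccc(OC)cc2)[C@H](c2ccc(OC)cc2)[C@H]1C(=O)c1nccn1C.[O-]S(=O)(=O)C(F)(F)F | intermediate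
7 | 3,5-dimethoxyphenyl (1R,2R,3S,4S)-3,4-bis(4-methoxyphenyl)-2-(1-methyl-1H-imidazole-2-carbonyl)cyclobutane-1-carboxylate | O=C(Oc1cc(OC)cc(OC)c1)[C@@H]1[C@@H](c2ccc(OC)cc2)[C@H](c2ccc(OC)cc2)[C@H]1C(=O)c1nccn1C | intermediate
8 | 1,2,3,4-tetramethoxybenzene | COc1ccc(OC)c(OC)c1OC | starting material
9 | 2,3,4,5-tetramethoxyphenyllithium (formed in the flask in step 4) | [Li]c1cc(OC)c(OC)c(OC)c1OC | intermediate
10 | dimethyl 2,3,4,5-tetramethoxyphenylboronate (formed in the flask in step 4) | COB(OC)c1cc(OC)c(OC)c(OC)c1OC | intermediate
11 | 2,3,4,5-tetramethoxyphenol | COc1cc(O)c(OC)c(OC)c1OC | intermediate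
12 | 1,3-dimethyl-2-{[(1R,2R,3S,4S)-2-[(3,5-dimethoxyphenoxy)carbonyl]-3,4-bis(4-methoxyphenyl)cyclobutyl]carbonyl}imidazolium triflate (formed in the flask in step 5) | O=C(Oc1cc(OC)cc(OC)c1)[C@@H]1[C@@H](c2ccc(OC)cc2)[C@H](c2ccc(OC)cc2)[C@H]1C(=O)c1n(C)cc[n+]1C.[O-]S(=O)(=O)C(F)(F)F | intermediate
13 | 1-(3,5-dimethoxyphenyl) 2-(2,3,4,5-tetramethoxyphenyl) (1R,2R,3S,4S)-3,4-bis(4-methoxyphenyl)cyclobutane-1,2-dicarboxylate | O=C(Oc1cc(OC)cc(OC)c1)[C@@H]1[C@@H](c2ccc(OC)cc2)[C@H](c2ccc(OC)cc2)[C@H]1C(=O)Oc1cc(OC)c(OC)c(OC)c1OC | intermediate
14 | (3R,4R)-5,7-dimethoxy-4-(4-methoxyphenyl)-3-[(3R,4R)-5,6,7,8-tetramethoxy-4-(4-methoxyphenyl)-2-oxochroman-3-yl]chroman-2-one (3,4-trans in both rings) | O=C1Oc2cc(OC)cc(OC)c2[C@@H](c2ccc(OC)cc2)[C@@H]1[C@@H]1C(=O)Oc2c(OC)c(OC)c(OC)c(OC)c2[C@H]1c1ccc(OC)cc1 | intermediate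
15 | dilithium bis-enolate of 14 (C3 and C3′ planar; C4 and C4′ as in 14; formed in the flask in step 7) | [Li+].[Li+].[O-]C1Oc2cc(OC)cc(OC)c2[C@@H](c2ccc(OC)cc2)C=1C1=C([O-])Oc2c(OC)c(OC)c(OC)c(OC)c2[C@H]1c1ccc(OC)cc1 | intermediate
16 | (3S,4R)-5,7-dimethoxy-4-(4-methoxyphenyl)-3-[(3S,4R)-5,6,7,8-tetramethoxy-4-(4-methoxyphenyl)-2-oxochroman-3-yl]chroman-2-one (3,4-cis in both rings) | O=C1Oc2cc(OC)cc(OC)c2[C@@H](c2ccc(OC)cc2)[C@H]1[C@H]1C(=O)Oc2c(OC)c(OC)c(OC)c(OC)c2[C@H]1c1ccc(OC)cc1 | intermediate
17 | (3S,4R)-5,7-dihydroxy-4-(4-hydroxyphenyl)-3-[(3S,4R)-5,6,7,8-tetrahydroxy-4-(4-hydroxyphenyl)-2-oxochroman-3-yl]chroman-2-one | O=C1Oc2cc(O)cc(O)c2[C@@H](c2ccc(O)cc2)[C@H]1[C@H]1C(=O)Oc2c(O)c(O)c(O)c(O)c2[C@H]1c1ccc(O)cc1 | target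

## Step count and least certain steps

Total: 8 steps. Longest linear sequence: 7 steps (steps 1, 2, 3, 5, 6, 7 and 8, from 1 and 2); step 4 is a one-step branch from 8.

**Step 6 (proposed new method).** Several processes may go wrong.
- The hole may settle on the most electron-rich arene, the tetramethoxyphenyl ester, and not on the dianisylcyclobutane. The plan relies on reversible hole transfer within the molecule, with the strain-releasing bond cleavage as the only irreversible exit. If that exit is too slow, the ester arene is degraded instead.
- The opened radical cation may lose its C1–C2 bond (cycloreversion to two cinnamates) or close onto the second anisyl ring before the ester arenes capture it.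
- Facial control in the second, cation-based closure may be poor, which would leave 3′,4′-cis material.
- The product may be oxidised further at its doubly benzylic C4–H bonds.

Fallback, in known reaction types, from 13 back to 14: the bond cleavage is separated from the C–C bond formation. Electron-transfer photooxygenation of 13 (9,10-dicyanoanthracene as sensitiser, O2, MeCN, visible light) is a known way to trap the opened radical cation of a 1,2-diarylcyclobutane with oxygen. It should give 4-(3,5-dimethoxyphenyl) 5-(2,3,4,5-tetramethoxyphenyl) (4S,5S)-3,6-bis(4-methoxyphenyl)-1,2-dioxane-4,5-dicarboxylate F1. Reduction of the O–O bond with Zn and AcOH should give 1-(3,5-dimethoxyphenyl) 4-(2,3,4,5-tetramethoxyphenyl) (2S,3S)-2,3-bis[hydroxy(4-methoxyphenyl)methyl]butanedioate F2, which is used at once. BF3·OEt2 in CH2Cl2/HFIP at −40 °C then ionises each 4-methoxybenzylic alcohol, and the two aryl esters close the lactones by ordinary Friedel–Crafts alkylation to 14. The configuration at the two carbinol carbons of F1 and F2 is immaterial, because both are ionised.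

**Step 2 (key step).**
- Enantioselectivity may be eroded by sensitisation or direct excitation of unbound 3.
- Energy transfer from the low-energy sensitiser to the bound enone may be slow, so that E/Z isomerisation and catalyst inhibition by the basic product dominate.
- Other truxinate diastereomers or head-to-tail dimers may form if the first bond formation is less ordered than assumed.

Fallback, from 3 back to 4: control by catalyst is given up for a resolution. The dimerisation is run racemically with TsOH and the higher-energy fac-Ir(ppy)3, for which no discrimination between bound and free enone is needed. The racemate is resolved by preparative chromatography on a chiral stationary phase; 4 is kept and its enantiomer, [(1S,2S,3R,4R)-3,4-bis(4-methoxyphenyl)cyclobutane-1,2-diyl]bis[(1-methyl-1H-imidazol-2-yl)methanone] F3, is set aside.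

**Step 7.**
- The second deprotonation next to the first enolate may be incomplete.
- The aryl ester enolate may expel its phenoxide to a ketene, which an amine can capture before it recloses.
- Facial selectivity in the second protonation may be lower than in the first, because C3 is then already tetrahedral.

Fallback, from 14 back to 16: the dianion is avoided. Soft enolisation of 14 with TMSOTf and Et3N in CH2Cl2 should give the neutral bis(trimethylsilyl ketene acetal) of 14, F4. This is protonated at carbon with CF3CO2H at −78 °C, again from the face away from each 4-aryl group.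

**Step 3.** Over-methylation of 4 would give bis-imidazolium salt and hence the symmetrical bis(3,5-dimethoxyphenyl) ester. Under-methylation only costs recycling.

Fallback, from 4 back to 12: both imidazoles are methylated with excess MeOTf to the bis(1,3-dimethylimidazolium) bis(triflate) of 4, F5. One equivalent of 5 is then added slowly at −78 °C. The dication should be the stronger acylating agent, and loss of one charge slows the second substitution, so the mono-ester salt 12 should form. It is treated in the same flask with 11 as in step 5, which merges steps 3 and 5.

**Step 8.**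
- Under the Lewis acid, C3 and C3′ of the less stable cis lactones may drift back to trans.
- Cleavage of eight ethers may stop short.
- The tetrahydroxylated ring B may be oxidised by air during work-up.

Fallback, from 14 back to 17: the harsh step is moved in front of the labile centres. BBr3 is applied to the configurationally stable trans isomer 14 and should give the trans,trans octaphenol (3R,4R)-5,7-dihydroxy-4-(4-hydroxyphenyl)-3-[(3R,4R)-5,6,7,8-tetrahydroxy-4-(4-hydroxyphenyl)-2-oxochroman-3-yl]chroman-2-one F6. MOMCl and i-Pr2NEt convert it into the octakis(methoxymethyl) ether of F6, F7. LDA at −78 °C gives the dilithium bis-enolate of F7, F8, which is protonated with 2,6-di-tert-butyl-4-methylphenol as in step 7 to the 3,4-cis octakis(methoxymethyl) ether F9. Dilute aqueous HCl in THF at 40 °C then releases 17 without a strong Lewis acid.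

## Further compounds

F1 | step 6 | 4-(3,5-dimethoxyphenyl) 5-(2,3,4,5-tetramethoxyphenyl) (4S,5S)-3,6-bis(4-methoxyphenyl)-1,2-dioxane-4,5-dicarboxylate (epimers at C3 and C6) | O=C(Oc1cc(OC)cc(OC)c1)[C@@H]1C(c2ccc(OC)cc2)OOC(c2ccc(OC)cc2)[C@H]1C(=O)Oc1cc(OC)c(OC)c(OC)c1OC
F2 | step 6 | 1-(3,5-dimethoxyphenyl) 4-(2,3,4,5-tetramethoxyphenyl) (2S,3S)-2,3-bis[hydroxy(4-methoxyphenyl)methyl]butanedioate (epimers at the carbinol carbons) | O=C(Oc1cc(OC)cc(OC)c1)[C@H](C(O)c1ccc(OC)cc1)[C@@H](C(O)c1ccc(OC)cc1)C(=O)Oc1cc(OC)c(OC)c(OC)c1OC
F3 | step 2 | [(1S,2S,3R,4R)-3,4-bis(4-methoxyphenyl)cyclobutane-1,2-diyl]bis[(1-methyl-1H-imidazol-2-yl)methanone] | O=C(c1nccn1C)[C@H]1[C@H](c2ccc(OC)cc2)[C@@H](c2ccc(OC)cc2)[C@@H]1C(=O)c1nccn1C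
F4 | step 7 | bis(trimethylsilyl ketene acetal) of 14 (C4 and C4′ as in 14) | C[Si](C)(C)OC1Oc2cc(OC)cc(OC)c2[C@@H](c2ccc(OC)cc2)C=1C1=C(O[Si](C)(C)C)Oc2c(OC)c(OC)c(OC)c(OC)c2[C@H]1c1ccc(OC)cc1
F5 | step 3 | bis(1,3-dimethylimidazolium) bis(triflate) of 4 | O=C(c1n(C)cc[n+]1C)[C@@H]1[C@@H](c2ccc(OC)cc2)[C@H](c2ccc(OC)cc2)[C@H]1C(=O)c1n(C)cc[n+]1C.[O-]S(=O)(=O)C(F)(F)F.[O-]S(=O)(=O)C(F)(F)F
F6 | step 8 | (3R,4R)-5,7-dihydroxy-4-(4-hydroxyphenyl)-3-[(3R,4R)-5,6,7,8-tetrahydroxy-4-(4-hydroxyphenyl)-2-oxochroman-3-yl]chroman-2-one | O=C1Oc2cc(O)cc(O)c2[C@@H](c2ccc(O)cc2)[C@@H]1[C@@H]1C(=O)Oc2c(O)c(O)c(O)c(O)c2[C@H]1c1ccc(O)cc1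
F7 | step 8 | octakis(methoxymethyl) ether of F6 (3R,4R,3′R,4′R) | O=C1Oc2cc(OCOC)cc(OCOC)c2[C@@H](c2ccc(OCOC)cc2)[C@@H]1[C@@H]1C(=O)Oc2c(OCOC)c(OCOC)c(OCOC)c(OCOC)c2[C@H]1c1ccc(OCOC)cc1
F8 | step 8 | dilithium bis-enolate of F7 | [Li+].[Li+].[O-]C1Oc2cc(OCOC)cc(OCOC)c2[C@@H](c2ccc(OCOC)cc2)C=1C1=C([O-])Oc2c(OCOC)c(OCOC)c(OCOC)c(OCOC)c2[C@H]1c1ccc(OCOC)cc1
F9 | step 8 | octakis(methoxymethyl) ether of 17 (3S,4R,3′S,4′R) | O=C1Oc2cc(OCOC)cc(OCOC)c2[C@@H](c2ccc(OCOC)cc2)[C@H]1[C@H]1C(=O)Oc2c(OCOC)c(OCOC)c(OCOC)c(OCOC)c2[C@H]1c1ccc(OCOC)cc1
A1 | alternative 1 | (3S,4R)-5,7-dihydroxy-4-(4-hydroxyphenyl)-3-[(3S,4R)-4-(4-hydroxyphenyl)-5,6,7,8-tetramethoxy-2-oxochroman-3-yl]chroman-2-one | O=C1Oc2cc(O)cc(O)c2[C@@H](c2ccc(O)cc2)[C@H]1[C@H]1C(=O)Oc2c(OC)c(OC)c(OC)c(OC)c2[C@H]1c1ccc(O)cc1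
A2 | alternative 1 | cis-fused 2,6-bis(4-hydroxyphenyl)-3,7-dioxabicyclo[3.3.0]octane-4,8-dione, aryl groups exo (enantiomer whose ring-fusion carbons map onto C3 and C3′ of 17) | O=C1O[C@@H](c2ccc(O)cc2)[C@@H]2C(=O)O[C@@H](c3ccc(O)cc3)[C@H]12
A3 | alternative 1 | phloroglucinol | Oc1cc(O)cc(O)c1
A4 | alternative 2 | (2,4-cis)-2-ethoxy-6,7-dimethoxy-4-(4-methoxyphenyl)chromane-5,8-diol | CCO[C@@H]1C[C@H](c2ccc(OC)cc2)c2c(O)c(OC)c(OC)c(O)c2O1
A5 | alternative 3 | dimethyl (4R)-5,7-dihydroxy-4-(4-methoxyphenyl)-2-oxochromane-6,8-dicarboxylate | O=C1C[C@H](c2ccc(OC)cc2)c2c(O)c(C(=O)OC)c(O)c(C(=O)OC)c2O1
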